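## The problem

The target is a flavonol whose 2-aryl substituent is a 2,3-dihydrobenzofuran. In benzofuran numbering, C2 carries the 4-hydroxy-3-methoxyphenyl (guaiacyl) group, C3 a hydroxymethyl group, C4 the 3,5,7-trihydroxy-4-oxochromen-2-yl unit and C7 a hydroxyl; ring D is the furan and ring B its benzene. Ring B is therefore a 1,2,3,4-tetrasubstituted benzene (C7a–O, C7–O, C3a–C, C4–C) with C5 and C6 unsubstituted. The chromone sits on C4 next to the ring fusion, a position that neither oxygen substituent singles out for electrophilic substitution or metallation of a preformed dihydrobenzofuran. There are two stereocentres, C2 (R) and C3 (S), trans across ring D. C3 is a configurationally stable all-carbon centre and must be set absolutely. C2 is a benzylic ether carbon on an electron-rich arene that can ionise and then settles trans to C3, so C3 can correct C2 but not the reverse. The same C2–O1 bond is the fragile point towards acid and over-reduction, and the flavonol with its phenols is sensitive to oxidants and to base in air. This argues for carrying the hydroxyls as ethers that leave in one neutral final step and for building the chromone late from a one-carbon arm at C4. The feature that makes the key step possible is the edge C7a(O)–C7(O)–C6(H)–C5(H) of ring B. It is the C3–C4–C5–C6 edge of a 3,4-dialkoxypyridazine, while C3a and C4 are the two carbons of an alkyne that the pyridazine C3 oxygen (O1) holds through C2 and C3.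

## Retrosynthesis

**24 to 23.** Five O–benzyl bonds are cut last. All hydroxyls of 24 except the chelated flavonol 3-OH are traced to benzyl ethers in 23, so that one neutral hydrogenolysis ends the synthesis. Silyl or acyl groups would not survive the basic condensation and the oxidations of the chromone construction, and acid-labile groups would endanger the C2–O1 bond on removal. Compound 23 is no simpler in skeleton but is a robust, non-phenolic carrier. The forward reaction must cleave four aryl and one alkyl benzyl ether while sparing the benzylic C2–O1 bond of ring D.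

**23 to 17 and 19.** The chromone is dismantled along classical lines. The C3 hydroxyl is removed (forward: epoxidation of flavone 21 to epoxide 22 and acid-induced opening). The pyranone O–C2 bond is cut to the 2'-hydroxychalcone 20. The enone C=C bond is cut to aldehyde 17 and acetophenone 19, itself the dibenzyl ether of 18. The shorter peroxide closure of 20 directly to 23 was set aside because a 6'-alkoxy group steers that reaction towards aurones. Joining a finished chromone to C4 by cross-coupling was set aside because the bond lies ortho to the ring fusion. The gain is large: the whole chromone shrinks to a formyl group on C4. The forward steps need a base-mediated condensation at a hindered aldehyde that leaves C3 alone, and two oxidations that spare the electron-rich arenes and benzylic ethers.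

**17 to 15.** The formyl group of 17 is traced through benzylic alcohol 16 to silyl ether 15 (O–Si cut and change of oxidation level). Carrying the arm as a protected carbinol keeps the alkyne from which it derives electron-neutral and inert to the organozinc and alkoxide chemistry used earlier. Two routine steps are the price.

**15 to 13 (key disconnection).** The bonds C7a–C3a and C4–C5 are cut and the two nitrogens of a pyridazine are placed back across C7a and C5, giving pyridazinyl ether 13 by way of the bridged adduct 14. This removes rings B and D at once and leaves an acyclic ether of a simple diazine. Cuts within ring D alone (O1–C2, C2–C3 or C3–C3a) would all leave the tetrasubstituted benzene to be assembled with its four neighbours in the right order, which is the hard part here. The diazine cut makes that order a matter of connectivity. The stereocentres are not involved and can be set in the open chain. The forward reaction must be a purely thermal cycloaddition–cycloreversion that is faster than cleavage of the benzylic C–O bond of 13.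

**13 to 9 and 11.** The aryl–O bond of 13 is cut to secondary alcohol 9 (as its alkoxide 12) and chlorodiazine 11; 11 goes back to 10 by cutting its C4–O bond. Substitution at the heteroaryl carbon leaves the carbinol C–O bond, and with it C2 of the target, untouched. Alkylating a pyridazinone with an activated form of 9 would invert or scramble that centre and favours nitrogen. The order on 10 follows its reactivity: C4 reacts first, so the benzyloxy group goes on first and 12 is left with the only remaining chloride. The forward step asks a hindered alkoxide to displace chloride from a deactivated ring without base damage at the propargylic position.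

**9 to 6 and 7.** The C1–C2 bond of 9 (C2–C3 of the target) is cut to aldehyde 7 and propargylic mesylate 6, joined through allenylzinc 8. This one bond formation creates both stereocentres, places the alkyne where the cycloaddition needs it and brings in the future C4 arm. An aldol or crotylation route to the same diad would still have to convert a carbonyl or alkene into the substituted alkyne. The forward reaction needs complete transfer of chirality from 6 to C2 and anti selectivity at C1 with an aromatic aldehyde.

**6 to 1 and 2.** Mesylate 6 comes from alcohol 5 (S–O cut), 5 from ynone 4 by removing the carbinol hydrogen, and 4 from terminal alkyne 1 and amide 2 by cutting the acyl–alkynyl bond (forward through acetylide 3). A catalytic ketone reduction was preferred to direct asymmetric alkynylation of an unbranched α-alkoxy aldehyde, a poor substrate class for the latter, whereas alkynyl ketones are among the best for the former. All absolute stereochemistry thus rests on one catalytic reduction.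

## Roads not taken

**Alternative 1:** The cut runs through ring D at C2–C3 and O1–C2, with ring B bought as an arene. Sulfone A2 would release an ortho-quinone methide (C7a=O, C3a=C3) under a carbonate base. The ylide of a chiral guaiacylmethyl sulfonium salt such as A3 would add at C3, and the phenoxide would displace the sulfide at C2 to give bromide A1.
- Merits: ring D and both stereocentres arise in one mild step, trans through anti-periplanar closure of the betaine. The C4 bromide of A1 could be converted into aldehyde 17 by halogen–metal exchange and formylation. This road would reach 17 in fewer steps and with no high-temperature step.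
- Weak points: the absolute configuration depends on a stoichiometric chiral sulfide whose induction with benzyl-type ylides and quinone methides is substrate-dependent. The quinone methide from A2 has hydrogens next to the methide carbon that permit tautomerisation to an ortho-vinylphenol, and that carbon is flanked by the C4 bromine. A2 is itself a contiguously tetrasubstituted benzene that must be made by selective aromatic substitution.
- Comparison: against the better step count, the chosen plan offers a C3 configuration from a catalytic ketone reduction relayed stereospecifically, and a ring B substitution pattern that cannot come out wrong.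

**Alternative 2:** The cut is the C3–C3a bond, made by ring contraction. Irradiation of the 3-diazochroman-4-one A5 in methanol would expel N2, shift aryl carbon C3a from the carbonyl carbon to the carbene carbon and trap the ketene as methyl ester A4.
- Merits: A5 is reached by classical flavanone chemistry from aldehyde 7, ring B never has to be built, the reaction runs at room temperature, and the C3 ester can be equilibrated to trans before reduction to the hydroxymethyl group.
- Weak points: C2 is the only stereocentre of A5 and is labile, because 2-arylchromanones with electron-rich aryl groups open to chalcones by retro-oxa-Michael reaction under the basic conditions of diazo transfer. The carbene next to C2–H can undergo 1,2-hydrogen shift to a flavone in competition with the Wolff rearrangement. The aryl bromide and benzyl ethers are not innocent under ultraviolet light. After A4, ester reduction, O-benzylation and formylation at C4 are still needed, so the route is not shorter.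
- Comparison: this road is better in needing no forcing thermolysis and in using an inexpensive arene for ring B. The chosen plan answers with stereocentres that are never α to a carbonyl or exposed to ring opening, and with the C4 carbon arm installed in the ring-forming step itself.

**Alternative 3:** The cuts are C4–C(alkyne) and C3a–C3. A hindered lithium amide would deprotonate triflate A7 at C3a and expel triflate to give the C3a≡C4 aryne. A lithium silylacetylide would add at C4, and the resulting C3a aryllithium would open the tethered epoxide at C3 in a 5-exo sense to give A6.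
- Merits: the stereocentres of A7 derive from asymmetric epoxidation chemistry of reliable absolute sense, and C3 is fixed by a stereospecific SN2 opening. This is firmer than the anti selectivity the chosen plan needs from an aromatic aldehyde. Ring D and the C4 substituent arrive in one operation, and the C4 alkyne of A6 could be acylated and cyclised to the chromone, shortening the end game.
- Weak points: three anionic events must run in sequence in one flask. The amide base itself adds to arynes. C2–H of A7 is benzylic and α to oxygen, and its removal would fragment the neighbouring epoxide. Ortho-metallated aryl triflates can rearrange (anionic thia-Fries) instead of eliminating.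
- Comparison: in step count and stereochemical security this road is at least the equal of the chosen one. The chosen plan sets against it a unimolecular, neutral, reagent-free key step of a known reaction type whose regiochemistry is dictated by the tether.

Key step: step 7

Assumptions: compounds 1, 2, 7, 10 and 18 are taken as commercial. The sense of induction in step 2 is taken to follow that of simple alkynyl ketones (alkynyl group in the aryl site); if it does not, the mirror-image catalyst would be used.

## Route

Step 1
Reactants: 1 tert-butyldimethyl(prop-2-yn-1-yloxy)silane; 2 2-(benzyloxy)-N-methoxy-N-methylacetamide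
Product: 4 1-(benzyloxy)-5-[(tert-butyldimethylsilyl)oxy]pent-3-yn-2-one, via lithium acetylide 3 (not isolated)
Conditions: n-BuLi, THF, −78 °C; then 2, −78 to −20 °C
Reagents that add atoms: none
Why: Weinreb ketone synthesis; acetylide 3 adds once to the N-methoxy-N-methylamide and the chelated tetrahedral adduct collapses to the ynone only on work-up, so over-addition should not occur.

Step 2
Reactants: 4 1-(benzyloxy)-5-[(tert-butyldimethylsilyl)oxy]pent-3-yn-2-one
Product: 5 (2R)-1-(benzyloxy)-5-[(tert-butyldimethylsilyl)oxy]pent-3-yn-2-ol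
Conditions: Ru[(S,S)-TsDPEN](p-cymene) (1 mol%), i-PrOH, rt
Reagents that add atoms: none
Why: Noyori asymmetric transfer hydrogenation of an alkynyl ketone under base-free conditions that spare the ynone; the alkynyl group takes the place of the aryl group in the six-membered hydride-transfer transition state, so the (S,S) catalyst should give the 2R alcohol (R only because CH2OBn outranks the alkynyl group).

Step 3
Reactants: 5 (2R)-1-(benzyloxy)-5-[(tert-butyldimethylsilyl)oxy]pent-3-yn-2-ol
Product: 6 (2R)-1-(benzyloxy)-5-[(tert-butyldimethylsilyl)oxy]pent-3-yn-2-yl methanesulfonate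
Conditions: MsCl, Et3N, CH2Cl2, −40 to 0 °C
Reagents that add atoms: methanesulfonyl chloride, CS(=O)(=O)Cl
Why: Standard O-sulfonylation; no bond to the stereocentre is broken, so the configuration is retained, and the mesylate is used without chromatography.

Step 4
Reactants: 6 (2R)-1-(benzyloxy)-5-[(tert-butyldimethylsilyl)oxy]pent-3-yn-2-yl methanesulfonate; 7 4-(benzyloxy)-3-methoxybenzaldehyde
Product: 9 (1R,2S)-2-[(benzyloxy)methyl]-1-[4-(benzyloxy)-3-methoxyphenyl]-5-[(tert-butyldimethylsilyl)oxy]pent-3-yn-1-ol, via allenyl(ethyl)zinc 8 (not isolated)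
Conditions: Pd(OAc)2 (5 mol%), PPh3 (5 mol%), Et2Zn (3 equiv), THF, −20 °C
Reagents that add atoms: none
Why: Marshall–Tamaru propargylation; zerovalent palladium displaces the mesylate in an anti SN2' sense, transmetallation gives the (aR)-allenylzinc 8, and its syn SE2' addition to the aldehyde through a cyclic zinc-bound transition state gives the homopropargylic alcohol. C2 arises by net inversion of the mesylate carbon (R to S), and C1 is set R because the aryl group turns away from the CH2OBn substituent of the allene in that transition state, which is the anti pathway.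

Step 5
Reactants: 10 3,4-dichloropyridazine
Product: 11 4-(benzyloxy)-3-chloropyridazine
Conditions: BnOH (1.0 equiv), NaH, THF, 0 °C to rt
Reagents that add atoms: benzyl alcohol, OCc1ccccc1
Why: Nucleophilic aromatic substitution; C4 (para-like to N1) is the more electrophilic carbon of 3,4-dichloropyridazine, so one equivalent of alkoxide should replace only the 4-chloride, and the new alkoxy group then deactivates the ring towards a second substitution.

Step 6
Reactants: 9 (1R,2S)-2-[(benzyloxy)methyl]-1-[4-(benzyloxy)-3-methoxyphenyl]-5-[(tert-butyldimethylsilyl)oxy]pent-3-yn-1-ol; 11 4-(benzyloxy)-3-chloropyridazine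
Product: 13 4-(benzyloxy)-3-{[(1R,2S)-2-[(benzyloxy)methyl]-1-[4-(benzyloxy)-3-methoxyphenyl]-5-[(tert-butyldimethylsilyl)oxy]pent-3-yn-1-yl]oxy}pyridazine, via sodium alkoxide 12 (not isolated)
Conditions: NaH, THF/DMF (4:1), 0 °C; then 11, 0 °C to rt
Reagents that add atoms: none
Why: Nucleophilic aromatic substitution at C3 of the chlorodiazine (α to N2) by the secondary alkoxide; the carbinol C–O bond is not broken, so both stereocentres are retained.

Step 7
Reactants: 13 4-(benzyloxy)-3-{[(1R,2S)-2-[(benzyloxy)methyl]-1-[4-(benzyloxy)-3-methoxyphenyl]-5-[(tert-butyldimethylsilyl)oxy]pent-3-yn-1-yl]oxy}pyridazine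
Product: 15 (2R,3S)-7-(benzyloxy)-3-[(benzyloxy)methyl]-2-[4-(benzyloxy)-3-methoxyphenyl]-4-{[(tert-butyldimethylsilyl)oxy]methyl}-2,3-dihydro-1-benzofuran, via bridged diaza cycloadduct 14 (not isolated)
Conditions: 1,3,5-triisopropylbenzene (0.01 M, degassed), 2,6-di-tert-butyl-4-methylpyridine (0.2 equiv), 190 °C, sealed tube
Reagents that add atoms: none
Why: Thermal intramolecular inverse-electron-demand [4+2] cycloaddition in which the electron-poor 1,2-diazine is the four-electron component across its C3 and C6 and the tethered alkyne is the two-electron component, giving the 2,3-diazabicyclo[2.2.2]octatriene 14, which loses N2 by retro-[4+2] and so delivers the benzene ring irreversibly. The closest known reaction type is the thermolysis of 3-(alk-3-ynyloxy)pyridazines to 2,3-dihydrobenzofurans. Ring D closes in the cycloaddition itself as the five-membered ring spanned by the three-atom O–C–C tether (bond C7a–C3a, exo with respect to the alkyne), and ring B is completed by the second bond C4–C5 and the cycloreversion. No stereocentre is formed: the bridgeheads of 14 become sp2 on loss of N2, and C2 and C3 are not involved, so the anti arrangement of 13 becomes the trans arrangement of 15. The selectivity needed is regiochemical and chemical. The first is fixed because the tether lets the inner alkyne carbon reach only the ipso carbon C3 of the diazine and the outer one only C6, which places the silyloxymethyl group at C4, the benzyloxy group at C7 and hydrogen at C5 and C6. The second, cycloaddition ahead of heterolysis or elimination of the benzylic pyridazinyl ether, is helped by the two substituents on the tether (Thorpe–Ingold effect), by the non-polar solvent and by the hindered pyridine base that removes adventitious acid.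

Step 8
Reactants: 15 (2R,3S)-7-(benzyloxy)-3-[(benzyloxy)methyl]-2-[4-(benzyloxy)-3-methoxyphenyl]-4-{[(tert-butyldimethylsilyl)oxy]methyl}-2,3-dihydro-1-benzofuran
Product: 16 [(2R,3S)-7-(benzyloxy)-3-[(benzyloxy)methyl]-2-[4-(benzyloxy)-3-methoxyphenyl]-2,3-dihydro-1-benzofuran-4-yl]methanol
Conditions: TBAF, THF, 0 °C to rt
Reagents that add atoms: none
Why: Fluoride-mediated cleavage of a primary silyl ether; benzyl ethers and the ring D ether are inert to fluoride.

Step 9
Reactants: 16 [(2R,3S)-7-(benzyloxy)-3-[(benzyloxy)methyl]-2-[4-(benzyloxy)-3-methoxyphenyl]-2,3-dihydro-1-benzofuran-4-yl]methanol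
Product: 17 (2R,3S)-7-(benzyloxy)-3-[(benzyloxy)methyl]-2-[4-(benzyloxy)-3-methoxyphenyl]-2,3-dihydro-1-benzofuran-4-carbaldehyde
Conditions: MnO2 (activated, excess), CH2Cl2, rt
Reagents that add atoms: none
Why: Selective oxidation of a benzylic alcohol to the aryl aldehyde under neutral heterogeneous conditions that do not endanger the acid-sensitive C2–O1 bond and cannot over-oxidise.

Step 10
Reactants: 18 1-(2,4,6-trihydroxyphenyl)ethan-1-one
Product: 19 1-[2,4-bis(benzyloxy)-6-hydroxyphenyl]ethan-1-one
Conditions: BnBr (2.1 equiv), K2CO3, DMF, rt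
Reagents that add atoms: benzyl bromide, BrCc1ccccc1
Why: Williamson etherification; the hydroxyl hydrogen-bonded to the acetyl carbonyl is the least nucleophilic, so two equivalents of benzyl bromide should leave it free, as the later chalcone cyclisation requires.

Step 11
Reactants: 17 (2R,3S)-7-(benzyloxy)-3-[(benzyloxy)methyl]-2-[4-(benzyloxy)-3-methoxyphenyl]-2,3-dihydro-1-benzofuran-4-carbaldehyde; 19 1-[2,4-bis(benzyloxy)-6-hydroxyphenyl]ethan-1-one
Product: 20 (2E)-1-[2,4-bis(benzyloxy)-6-hydroxyphenyl]-3-[(2R,3S)-7-(benzyloxy)-3-[(benzyloxy)methyl]-2-[4-(benzyloxy)-3-methoxyphenyl]-2,3-dihydro-1-benzofuran-4-yl]prop-2-en-1-one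
Conditions: KOH (50% aq), EtOH/THF, rt
Reagents that add atoms: none
Why: Claisen–Schmidt condensation of a non-enolisable aryl aldehyde with the methyl ketone; E1cB dehydration gives the E enone, and the C3–H of ring D is not acidic enough to be touched by hydroxide.

Step 12
Reactants: 20 (2E)-1-[2,4-bis(benzyloxy)-6-hydroxyphenyl]-3-[(2R,3S)-7-(benzyloxy)-3-[(benzyloxy)methyl]-2-[4-(benzyloxy)-3-methoxyphenyl]-2,3-dihydro-1-benzofuran-4-yl]prop-2-en-1-one
Product: 21 5,7-bis(benzyloxy)-2-[(2R,3S)-7-(benzyloxy)-3-[(benzyloxy)methyl]-2-[4-(benzyloxy)-3-methoxyphenyl]-2,3-dihydro-1-benzofuran-4-yl]-4H-chromen-4-one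
Conditions: I2 (10 mol%), DMSO, 120 °C
Reagents that add atoms: none
Why: Iodine-catalysed oxidative cyclisation of a 2'-hydroxychalcone to the flavone (oxa-Michael closure followed by iodination–elimination), with DMSO as the terminal oxidant that regenerates iodine.

Step 13
Reactants: 21 5,7-bis(benzyloxy)-2-[(2R,3S)-7-(benzyloxy)-3-[(benzyloxy)methyl]-2-[4-(benzyloxy)-3-methoxyphenyl]-2,3-dihydro-1-benzofuran-4-yl]-4H-chromen-4-one
Product: 23 5,7-bis(benzyloxy)-2-[(2R,3S)-7-(benzyloxy)-3-[(benzyloxy)methyl]-2-[4-(benzyloxy)-3-methoxyphenyl]-2,3-dihydro-1-benzofuran-4-yl]-3-hydroxy-4H-chromen-4-one, via flavone 2,3-epoxide 22 (not isolated)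
Conditions: dimethyldioxirane (acetone solution, excess), CH2Cl2, 0 °C; then p-TsOH (cat.), CH2Cl2, rt
Reagents that add atoms: dimethyldioxirane, CC1(C)OO1
Why: Epoxidation of the chromone C2=C3 bond, made electron-rich enough by the ring oxygen and the 5,7-dialkoxy groups, followed by acid-induced opening of the epoxide at C2 and loss of the C3 proton to give the 3-hydroxyflavone; this is the established way to hydroxylate benzyl-protected flavones at C3.

Step 14
Reactants: 23 5,7-bis(benzyloxy)-2-[(2R,3S)-7-(benzyloxy)-3-[(benzyloxy)methyl]-2-[4-(benzyloxy)-3-methoxyphenyl]-2,3-dihydro-1-benzofuran-4-yl]-3-hydroxy-4H-chromen-4-one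
Product: 24 3,5,7-trihydroxy-2-[(2R,3S)-7-hydroxy-2-(4-hydroxy-3-methoxyphenyl)-3-(hydroxymethyl)-2,3-dihydro-1-benzofuran-4-yl]-4H-chromen-4-one
Conditions: H2 (1 atm), Pd(OH)2/C, THF/MeOH, rt
Reagents that add atoms: none
Why: Catalytic hydrogenolysis of four aryl and one alkyl benzyl ether under neutral conditions; the flavonol double bond is part of a vinylogous ester and the cyclic C2–O1 ether is cleaved far more slowly than O-benzyl groups, so stopping at full debenzylation should be possible.

## Compound list

1 | tert-butyldimethyl(prop-2-yn-1-yloxy)silane | C#CCO[Si](C)(C)C(C)(C)C | starting material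
2 | 2-(benzyloxy)-N-methoxy-N-methylacetamide | CON(C)C(=O)COCc1ccccc1 | starting material
3 | lithium 3-[(tert-butyldimethylsilyl)oxy]prop-1-yn-1-ide | [Li]C#CCO[Si](C)(C)C(C)(C)C | intermediate (not isolated)
4 | 1-(benzyloxy)-5-[(tert-butyldimethylsilyl)oxy]pent-3-yn-2-one | O=C(COCc1ccccc1)C#CCO[Si](C)(C)C(C)(C)C | intermediate
5 | (2R)-1-(benzyloxy)-5-[(tert-butyldimethylsilyl)oxy]pent-3-yn-2-ol | O[C@@H](COCc1ccccc1)C#CCO[Si](C)(C)C(C)(C)C | intermediate
6 | (2R)-1-(benzyloxy)-5-[(tert-butyldimethylsilyl)oxy]pent-3-yn-2-yl methanesulfonate | CS(=O)(=O)O[C@@H](COCc1ccccc1)C#CCO[Si](C)(C)C(C)(C)C | intermediate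
7 | 4-(benzyloxy)-3-methoxybenzaldehyde | COc1cc(C=O)ccc1OCc1ccccc1 | starting material
8 | {(aR)-5-(benzyloxy)-1-[(tert-butyldimethylsilyl)oxy]penta-2,3-dien-2-yl}(ethyl)zinc | CC[Zn]C(CO[Si](C)(C)C(C)(C)C)=[C@]=C([H])COCc1ccccc1 | intermediate (not isolated)
9 | (1R,2S)-2-[(benzyloxy)methyl]-1-[4-(benzyloxy)-3-methoxyphenyl]-5-[(tert-butyldimethylsilyl)oxy]pent-3-yn-1-ol | COc1cc([C@H](O)[C@H](COCc2ccccc2)C#CCO[Si](C)(C)C(C)(C)C)ccc1OCc1ccccc1 | intermediate
10 | 3,4-dichloropyridazine | Clc1ccnnc1Cl | starting material
11 | 4-(benzyloxy)-3-chloropyridazine | Clc1nnccc1OCc1ccccc1 | intermediate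
12 | sodium (1R,2S)-2-[(benzyloxy)methyl]-1-[4-(benzyloxy)-3-methoxyphenyl]-5-[(tert-butyldimethylsilyl)oxy]pent-3-yn-1-olate | COc1cc([C@H]([O-])[C@H](COCc2ccccc2)C#CCO[Si](C)(C)C(C)(C)C)ccc1OCc1ccccc1.[Na+] | intermediate (not isolated)
13 | 4-(benzyloxy)-3-{[(1R,2S)-2-[(benzyloxy)methyl]-1-[4-(benzyloxy)-3-methoxyphenyl]-5-[(tert-butyldimethylsilyl)oxy]pent-3-yn-1-yl]oxy}pyridazine | COc1cc([C@H](Oc2nnccc2OCc2ccccc2)[C@H](COCc2ccccc2)C#CCO[Si](C)(C)C(C)(C)C)ccc1OCc1ccccc1 | intermediate
14 | (2R,3S)-7-(benzyloxy)-3-[(benzyloxy)methyl]-2-[4-(benzyloxy)-3-methoxyphenyl]-4-{[(tert-butyldimethylsilyl)oxy]methyl}-2,3,5,7a-tetrahydro-5,7a-epidiazeno-1-benzofuran (either configuration at bridgeheads C5 and C7a) | COc1cc([C@@H]2OC34N=NC(C=C3OCc3ccccc3)C(CO[Si](C)(C)C(C)(C)C)=C4[C@H]2COCc2ccccc2)ccc1OCc1ccccc1 | intermediate (not isolated)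
15 | (2R,3S)-7-(benzyloxy)-3-[(benzyloxy)methyl]-2-[4-(benzyloxy)-3-methoxyphenyl]-4-{[(tert-butyldimethylsilyl)oxy]methyl}-2,3-dihydro-1-benzofuran | COc1cc([C@@H]2Oc3c(OCc4ccccc4)ccc(CO[Si](C)(C)C(C)(C)C)c3[C@H]2COCc2ccccc2)ccc1OCc1ccccc1 | intermediate
16 | [(2R,3S)-7-(benzyloxy)-3-[(benzyloxy)methyl]-2-[4-(benzyloxy)-3-methoxyphenyl]-2,3-dihydro-1-benzofuran-4-yl]methanol | COc1cc([C@@H]2Oc3c(OCc4ccccc4)ccc(CO)c3[C@H]2COCc2ccccc2)ccc1OCc1ccccc1 | intermediate
17 | (2R,3S)-7-(benzyloxy)-3-[(benzyloxy)methyl]-2-[4-(benzyloxy)-3-methoxyphenyl]-2,3-dihydro-1-benzofuran-4-carbaldehyde | COc1cc([C@@H]2Oc3c(OCc4ccccc4)ccc(C=O)c3[C@H]2COCc2ccccc2)ccc1OCc1ccccc1 | intermediate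
18 | 1-(2,4,6-trihydroxyphenyl)ethan-1-one | CC(=O)c1c(O)cc(O)cc1O | starting material
19 | 1-[2,4-bis(benzyloxy)-6-hydroxyphenyl]ethan-1-one | CC(=O)c1c(O)cc(OCc2ccccc2)cc1OCc1ccccc1 | intermediate
20 | (2E)-1-[2,4-bis(benzyloxy)-6-hydroxyphenyl]-3-[(2R,3S)-7-(benzyloxy)-3-[(benzyloxy)methyl]-2-[4-(benzyloxy)-3-methoxyphenyl]-2,3-dihydro-1-benzofuran-4-yl]prop-2-en-1-one | COc1cc([C@@H]2Oc3c(OCc4ccccc4)ccc(/C=C/C(=O)c4c(O)cc(OCc5ccccc5)cc4OCc4ccccc4)c3[C@H]2COCc2ccccc2)ccc1OCc1ccccc1 | intermediate
21 | 5,7-bis(benzyloxy)-2-[(2R,3S)-7-(benzyloxy)-3-[(benzyloxy)methyl]-2-[4-(benzyloxy)-3-methoxyphenyl]-2,3-dihydro-1-benzofuran-4-yl]-4H-chromen-4-one | COc1cc([C@@H]2Oc3c(OCc4ccccc4)ccc(-c4cc(=O)c5c(OCc6ccccc6)cc(OCc6ccccc6)cc5o4)c3[C@H]2COCc2ccccc2)ccc1OCc1ccccc1 | intermediate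
22 | 4,6-bis(benzyloxy)-1a-[(2R,3S)-7-(benzyloxy)-3-[(benzyloxy)methyl]-2-[4-(benzyloxy)-3-methoxyphenyl]-2,3-dihydro-1-benzofuran-4-yl]-1a,7a-dihydro-7H-oxireno[2,3-b]chromen-7-one (2,3-epoxide of 21; either epoxide face) | COc1cc([C@@H]2Oc3c(OCc4ccccc4)ccc(C45OC4C(=O)c4c(OCc6ccccc6)cc(OCc6ccccc6)cc4O5)c3[C@H]2COCc2ccccc2)ccc1OCc1ccccc1 | intermediate (not isolated)
23 | 5,7-bis(benzyloxy)-2-[(2R,3S)-7-(benzyloxy)-3-[(benzyloxy)methyl]-2-[4-(benzyloxy)-3-methoxyphenyl]-2,3-dihydro-1-benzofuran-4-yl]-3-hydroxy-4H-chromen-4-one | COc1cc([C@@H]2Oc3c(OCc4ccccc4)ccc(-c4oc5cc(OCc6ccccc6)cc(OCc6ccccc6)c5c(=O)c4O)c3[C@H]2COCc2ccccc2)ccc1OCc1ccccc1 | intermediate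
24 | 3,5,7-trihydroxy-2-[(2R,3S)-7-hydroxy-2-(4-hydroxy-3-methoxyphenyl)-3-(hydroxymethyl)-2,3-dihydro-1-benzofuran-4-yl]-4H-chromen-4-one | COc1cc([C@@H]2Oc3c(O)ccc(-c4oc5cc(O)cc(O)c5c(=O)c4O)c3[C@H]2CO)ccc1O | target

## Step count and risk

Total: 14 steps. Longest linear sequence: 12 steps (steps 1–4, 6–9 and 11–14); steps 5 and 10 prepare 11 and 19.

**Step 7 (key step).** The cycloaddition is slowed by the donor alkoxy group on the diazine and by the internal alkyne. Thermal cleavage of the benzylic pyridazinyl ether may then overtake it, either by ionisation assisted by the para-benzyloxy group or by elimination towards the propargylic hydrogen with release of the pyridazinone. The fallback removes the donor from the aryl ring for the thermolysis. It sets out from 6 and returns at 15.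
- The propargylation of step 4 is run on 6 with 4-formyl-2-methoxyphenyl 4-methylbenzenesulfonate F1 to give 4-[(1R,2S)-2-[(benzyloxy)methyl]-5-[(tert-butyldimethylsilyl)oxy]-1-hydroxypent-3-yn-1-yl]-2-methoxyphenyl 4-methylbenzenesulfonate F2.
- Etherification with 11 as in step 6 gives 4-[(1R,2S)-2-[(benzyloxy)methyl]-1-{[4-(benzyloxy)pyridazin-3-yl]oxy}-5-[(tert-butyldimethylsilyl)oxy]pent-3-yn-1-yl]-2-methoxyphenyl 4-methylbenzenesulfonate F3.
- Thermolysis as in step 7 gives 4-[(2R,3S)-7-(benzyloxy)-3-[(benzyloxy)methyl]-4-{[(tert-butyldimethylsilyl)oxy]methyl}-2,3-dihydro-1-benzofuran-2-yl]-2-methoxyphenyl 4-methylbenzenesulfonate F4. The sulfonyloxy group no longer stabilises a benzylic cation in F3.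
- KOH in aqueous MeOH/THF at 40 °C cleaves the sulfonate to 4-[(2R,3S)-7-(benzyloxy)-3-[(benzyloxy)methyl]-4-{[(tert-butyldimethylsilyl)oxy]methyl}-2,3-dihydro-1-benzofuran-2-yl]-2-methoxyphenol F5.
- Benzylation (BnBr, K2CO3, DMF, rt) gives 15.

**Step 4.** Facial selectivity at the aromatic aldehyde may be poor (erosion of the anti preference), and some allenylzinc may be lost by 1,4-elimination of benzyloxide. Both epimers carry the same C2 configuration from 6, so the fallback corrects C1 thermodynamically after ring formation. It sets out from 6 and 7 and returns at 15.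
- The crude product of step 4 is taken on unseparated; it contains (1S,2S)-2-[(benzyloxy)methyl]-1-[4-(benzyloxy)-3-methoxyphenyl]-5-[(tert-butyldimethylsilyl)oxy]pent-3-yn-1-ol F6 beside 9.
- Step 6 converts the minor epimer into 4-(benzyloxy)-3-{[(1S,2S)-2-[(benzyloxy)methyl]-1-[4-(benzyloxy)-3-methoxyphenyl]-5-[(tert-butyldimethylsilyl)oxy]pent-3-yn-1-yl]oxy}pyridazine F7.
- Step 7 converts it into (2S,3S)-7-(benzyloxy)-3-[(benzyloxy)methyl]-2-[4-(benzyloxy)-3-methoxyphenyl]-4-{[(tert-butyldimethylsilyl)oxy]methyl}-2,3-dihydro-1-benzofuran F8, the cis isomer.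
- Catalytic BF3·OEt2 in CH2Cl2 at −40 °C should ionise the C2–O1 bond reversibly at the para-alkoxybenzylic carbon and let the ring reclose to the more stable trans isomer 15.

**Step 6.** Substitution at the alkoxy-deactivated C3 by a hindered secondary alkoxide may be slow. That leaves time for base-induced propargyl–allenyl isomerisation or 5-endo addition of the alkoxide to the alkyne. The fallback replaces the uncatalysed substitution by palladium-catalysed C–O cross-coupling of 9 with 11 ([Pd(allyl)Cl]2, RockPhos, Cs2CO3, toluene, 90 °C). It sets out from 9, returns at 13 and makes no new compound.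

**Step 12.** Acid formed from iodine at 120 °C may remove the benzyl group on the oxygen next to the carbonyl or ionise the C2–O1 bond of ring D. The fallback separates ring closure from dehydrogenation. It sets out from 20 and returns at 21.
- NaOAc in refluxing EtOH should close the oxa-Michael ring to 5,7-bis(benzyloxy)-2-[(2R,3S)-7-(benzyloxy)-3-[(benzyloxy)methyl]-2-[4-(benzyloxy)-3-methoxyphenyl]-2,3-dihydro-1-benzofuran-4-yl]-2,3-dihydro-4H-chromen-4-one F9 (both epimers at the new chromanone carbon).
- Aerobic dehydrogenation (Pd(O2CCF3)2, DMSO, O2, 80 °C) gives 21.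

**Step 13.** Epoxidation of the electron-poor chromone double bond is slow, so oxidation of benzylic ether C–H bonds or of the electron-rich arenes may compete. The fallback is anionic. It sets out from 21 and returns at 23.
- LDA in THF at −78 °C deprotonates C3 of the chromone; B(OMe)3 traps the anion as dimethyl {5,7-bis(benzyloxy)-2-[(2R,3S)-7-(benzyloxy)-3-[(benzyloxy)methyl]-2-[4-(benzyloxy)-3-methoxyphenyl]-2,3-dihydro-1-benzofuran-4-yl]-4-oxo-4H-chromen-3-yl}boronate F10 (not isolated).
- H2O2/AcOH oxidises the C–B bond in the same flask to give 23.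

## Further compounds

F1 | step 7 | 4-formyl-2-methoxyphenyl 4-methylbenzenesulfonate | COc1cc(C=O)ccc1OS(=O)(=O)c1ccc(C)cc1
F2 | step 7 | 4-[(1R,2S)-2-[(benzyloxy)methyl]-5-[(tert-butyldimethylsilyl)oxy]-1-hydroxypent-3-yn-1-yl]-2-methoxyphenyl 4-methylbenzenesulfonate | COc1cc([C@H](O)[C@H](COCc2ccccc2)C#CCO[Si](C)(C)C(C)(C)C)ccc1OS(=O)(=O)c1ccc(C)cc1
F3 | step 7 | 4-[(1R,2S)-2-[(benzyloxy)methyl]-1-{[4-(benzyloxy)pyridazin-3-yl]oxy}-5-[(tert-butyldimethylsilyl)oxy]pent-3-yn-1-yl]-2-methoxyphenyl 4-methylbenzenesulfonate | COc1cc([C@H](Oc2nnccc2OCc2ccccc2)[C@H](COCc2ccccc2)C#CCO[Si](C)(C)C(C)(C)C)ccc1OS(=O)(=O)c1ccc(C)cc1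
F4 | step 7 | 4-[(2R,3S)-7-(benzyloxy)-3-[(benzyloxy)methyl]-4-{[(tert-butyldimethylsilyl)oxy]methyl}-2,3-dihydro-1-benzofuran-2-yl]-2-methoxyphenyl 4-methylbenzenesulfonate | COc1cc([C@@H]2Oc3c(OCc4ccccc4)ccc(CO[Si](C)(C)C(C)(C)C)c3[C@H]2COCc2ccccc2)ccc1OS(=O)(=O)c1ccc(C)cc1
F5 | step 7 | 4-[(2R,3S)-7-(benzyloxy)-3-[(benzyloxy)methyl]-4-{[(tert-butyldimethylsilyl)oxy]methyl}-2,3-dihydro-1-benzofuran-2-yl]-2-methoxyphenol | COc1cc([C@@H]2Oc3c(OCc4ccccc4)ccc(CO[Si](C)(C)C(C)(C)C)c3[C@H]2COCc2ccccc2)ccc1O
F6 | step 4 | (1S,2S)-2-[(benzyloxy)methyl]-1-[4-(benzyloxy)-3-methoxyphenyl]-5-[(tert-butyldimethylsilyl)oxy]pent-3-yn-1-ol | COc1cc([C@@H](O)[C@H](COCc2ccccc2)C#CCO[Si](C)(C)C(C)(C)C)ccc1OCc1ccccc1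
F7 | step 4 | 4-(benzyloxy)-3-{[(1S,2S)-2-[(benzyloxy)methyl]-1-[4-(benzyloxy)-3-methoxyphenyl]-5-[(tert-butyldimethylsilyl)oxy]pent-3-yn-1-yl]oxy}pyridazine | COc1cc([C@@H](Oc2nnccc2OCc2ccccc2)[C@H](COCc2ccccc2)C#CCO[Si](C)(C)C(C)(C)C)ccc1OCc1ccccc1
F8 | step 4 | (2S,3S)-7-(benzyloxy)-3-[(benzyloxy)methyl]-2-[4-(benzyloxy)-3-methoxyphenyl]-4-{[(tert-butyldimethylsilyl)oxy]methyl}-2,3-dihydro-1-benzofuran | COc1cc([C@H]2Oc3c(OCc4ccccc4)ccc(CO[Si](C)(C)C(C)(C)C)c3[C@H]2COCc2ccccc2)ccc1OCc1ccccc1
F0 | step 6 | none | none
F9 | step 12 | 5,7-bis(benzyloxy)-2-[(2R,3S)-7-(benzyloxy)-3-[(benzyloxy)methyl]-2-[4-(benzyloxy)-3-methoxyphenyl]-2,3-dihydro-1-benzofuran-4-yl]-2,3-dihydro-4H-chromen-4-one (both epimers at chromanone C2) | COc1cc([C@@H]2Oc3c(OCc4ccccc4)ccc(C4CC(=O)c5c(OCc6ccccc6)cc(OCc6ccccc6)cc5O4)c3[C@H]2COCc2ccccc2)ccc1OCc1ccccc1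
F10 | step 13 | dimethyl {5,7-bis(benzyloxy)-2-[(2R,3S)-7-(benzyloxy)-3-[(benzyloxy)methyl]-2-[4-(benzyloxy)-3-methoxyphenyl]-2,3-dihydro-1-benzofuran-4-yl]-4-oxo-4H-chromen-3-yl}boronate | COc1cc([C@@H]2Oc3c(OCc4ccccc4)ccc(-c4oc5cc(OCc6ccccc6)cc(OCc6ccccc6)c5c(=O)c4B(OC)OC)c3[C@H]2COCc2ccccc2)ccc1OCc1ccccc1
A1 | alternative 1 | (2R,3S)-7-(benzyloxy)-3-[(benzyloxy)methyl]-4-bromo-2-[4-(benzyloxy)-3-methoxyphenyl]-2,3-dihydro-1-benzofuran | COc1cc([C@@H]2Oc3c(OCc4ccccc4)ccc(Br)c3[C@H]2COCc2ccccc2)ccc1OCc1ccccc1
A2 | alternative 1 | 6-(benzyloxy)-2-[2-(benzyloxy)-1-(4-methylbenzenesulfonyl)ethyl]-3-bromophenol (racemic) | Cc1ccc(S(=O)(=O)C(COCc2ccccc2)c2c(Br)ccc(OCc3ccccc3)c2O)cc1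
A3 | alternative 1 | (2R,5R)-1-[4-(benzyloxy)-3-methoxybenzyl]-2,5-dimethylthiolan-1-ium trifluoromethanesulfonate | C[C@@H]1CC[C@@H](C)[S+]1Cc1ccc(OCc2ccccc2)c(OC)c1.[O-]S(=O)(=O)C(F)(F)F
A4 | alternative 2 | methyl (2R,3R)-7-(benzyloxy)-4-bromo-2-[4-(benzyloxy)-3-methoxyphenyl]-2,3-dihydro-1-benzofuran-3-carboxylate | COc1cc([C@@H]2Oc3c(OCc4ccccc4)ccc(Br)c3[C@H]2C(=O)OC)ccc1OCc1ccccc1
A5 | alternative 2 | (2S)-8-(benzyloxy)-5-bromo-2-[4-(benzyloxy)-3-methoxyphenyl]-3-diazo-2,3-dihydro-4H-chromen-4-one | COc1cc([C@@H]2Oc3c(OCc4ccccc4)ccc(Br)c3C(=O)C2=[N+]=[N-])ccc1OCc1ccccc1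
A6 | alternative 3 | [(2R,3S)-7-(benzyloxy)-2-[4-(benzyloxy)-3-methoxyphenyl]-4-[(trimethylsilyl)ethynyl]-2,3-dihydro-1-benzofuran-3-yl]methanol | COc1cc([C@@H]2Oc3c(OCc4ccccc4)ccc(C#C[Si](C)(C)C)c3[C@H]2CO)ccc1OCc1ccccc1
A7 | alternative 3 | 4-(benzyloxy)-3-{(S)-[4-(benzyloxy)-3-methoxyphenyl][(2R)-oxiran-2-yl]methoxy}phenyl trifluoromethanesulfonate | COc1cc([C@H](Oc2cc(OS(=O)(=O)C(F)(F)F)ccc2OCc2ccccc2)[C@H]2CO2)ccc1OCc1ccccc1
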